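**Retrosynthetic overview**

1. Numbering: six-membered ring C1 (CH), C14 (CH2), C13 (C=O), C12 (C=C18H2), C11 (CH), C15 (CMe2). Large ring C1–C2–C3/C4 (epoxide, Me on C4)–C5–C6–C7/C8 (epoxide, Me on C8)–C9–C10 (OAc)–C11–C15.
2. Enabling feature: in the cyclohexanone, the carbonyl carbon C13 lies 1,4 to the quaternary C15 and next to the methylene-bearing C12. A C13–C15 bond that the target lacks turns this ring into a 2,2-dimethylcyclobutanol (C13, C14, C1, C15) carrying C12=C11 as an alkenyl group on C13. An alkoxy radical at C13 then releases a tertiary C15 radical facing an enone whose β-carbon is C11.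
3. Key disconnection: C11–C15, a retro two-atom ring expansion (6 → 4) that at the same time turns the 12-membered ring into a 14-membered ring. Then C4–C5 (B-alkyl Suzuki macrocyclisation) and C12–C13 (alkenyllithium plus cyclobutanone).
4. Fragments: cyclobutanone 8 (C1–C4, C13–C15) from (+)-α-pinene, which fixes C1. Alkenyl iodide 17 (C5–C12, C18) from but-2-yne-1,4-diol, with C10 set by catalytic propargylation.
5. Ring order: cyclobutane (chiral pool) → 14-membered ring → six- and 12-membered rings together in the key step → two epoxides (reagent control) → enone and acetate last.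

Key step: step 16

Assumption: in step 10 the (R)-phosphoric acid is taken to give the (R)-carbinol, by analogy with its allylboration sense; the (S)-acid would be used if the sense were opposite.

**Route**

Step 1
Reactants: 1 (1R,5R)-(+)-α-pinene
Product: 2 2-[(1S,3S)-3-acetyl-2,2-dimethylcyclobutyl]acetic acid (cis-pinonic acid)
Conditions: RuCl3·xH2O (2 mol %), NaIO4 (4 equiv), CCl4/MeCN/H2O, rt
Reagents that add atoms: sodium periodate, [Na+].[O-]I(=O)(=O)=O
Why: Oxidative cleavage of the trisubstituted alkene by RuO4 formed in the flask gives the methyl ketone and the acid and leaves both ring stereocentres untouched, so the side-chain carbon keeps the configuration needed at C1.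

Step 2
Reactants: 2 cis-pinonic acid
Product: 3 2-[(1S,3S)-3-acetoxy-2,2-dimethylcyclobutyl]acetic acid
Conditions: mCPBA (2 equiv), CHCl3, 40 °C
Reagents that add atoms: mCPBA, OOC(=O)c1cccc(Cl)c1
Why: Baeyer–Villiger oxidation, in which the secondary cyclobutyl carbon should migrate in preference to methyl and with retention.

Step 3
Reactants: 3 acetoxy acid
Product: 4 (1S,3R)-3-(2-hydroxyethyl)-2,2-dimethylcyclobutyl acetate
Conditions: BH3·SMe2, THF, 0 °C to rt; MeOH
Reagents that add atoms: none
Why: Chemoselective borane reduction of a carboxylic acid in the presence of an ester.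

Step 4
Reactants: 4 acetoxy alcohol
Product: 5 (1S,3S)-2,2-dimethyl-3-(2-oxoethyl)cyclobutyl acetate
Conditions: Dess–Martin periodinane, NaHCO3, CH2Cl2, 0 °C to rt
Reagents that add atoms: none
Why: Dess–Martin oxidation of a primary alcohol to the aldehyde under buffered, non-epimerising conditions.

Step 5
Reactants: 5 acetoxy aldehyde
Product: 6 (1S,3R)-3-[(2Z)-3-iodobut-2-en-1-yl]-2,2-dimethylcyclobutyl acetate
Conditions: EtPPh3I, n-BuLi, THF, 0 °C; I2, −78 °C; NaN(SiMe3)2, −20 °C; then 5, −78 °C
Reagents that add atoms: ethyltriphenylphosphonium iodide, CC[P+](c1ccccc1)(c1ccccc1)c1ccccc1.[I-]; iodine, II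
Why: Stork–Zhao olefination with the α-iodoethylidene ylide should give the (Z)-2-iodo-2-alkene (C2 cis to iodine), which fixes the later Z geometry of C3=C4.

Step 6
Reactants: 6 vinyl iodide acetate
Product: 7 (1S,3R)-3-[(2Z)-3-iodobut-2-en-1-yl]-2,2-dimethylcyclobutan-1-ol
Conditions: K2CO3, MeOH, rt
Reagents that add atoms: none
Why: Base-catalysed transesterification removes the acetate without affecting the vinyl iodide.

Step 7
Reactants: 7 cyclobutanol
Product: 8 (3R)-3-[(2Z)-3-iodobut-2-en-1-yl]-2,2-dimethylcyclobutan-1-one (fragment A)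
Conditions: Dess–Martin periodinane, NaHCO3, CH2Cl2, rt
Reagents that add atoms: none
Why: Dess–Martin oxidation of the secondary cyclobutanol; the stereocentre (later C1) is not α to the ketone and cannot epimerise.

Step 8
Reactants: 9 but-2-yne-1,4-diol
Product: 10 4-[(tert-butyldimethylsilyl)oxy]but-2-yn-1-ol
Conditions: NaH (1.0 equiv), THF, 0 °C; TBSCl (1.0 equiv)
Reagents that add atoms: tert-butyldimethylsilyl chloride, CC(C)(C)[Si](C)(C)Cl
Why: Monosilylation of a symmetric diol through its sparingly soluble monosodium alkoxide.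

Step 9
Reactants: 10 monosilyl ether
Product: 11 4-[(tert-butyldimethylsilyl)oxy]but-2-ynal
Conditions: Dess–Martin periodinane, NaHCO3, CH2Cl2, 0 °C
Reagents that add atoms: none
Why: Dess–Martin oxidation of a propargylic alcohol to the ynal.

Step 10
Reactants: 11 ynal
Product: 12 (4R)-1-[(tert-butyldimethylsilyl)oxy]hepta-2,6-diyn-4-ol
Conditions: allenylB(pin) (1.5 equiv), (R)-TRIP phosphoric acid (10 mol %), 4 Å MS, toluene, −30 °C
Reagents that add atoms: allenylboronic acid pinacol ester, C=C=CB1OC(C)(C)C(C)(C)O1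
Why: Chiral phosphoric acid-catalysed propargylation (SE2' allenylboration through a six-membered chair transition state) should set C10 by catalyst control of the aldehyde face.

Step 11
Reactants: 12 diynol
Product: 14 (4R,6E)-1-[(tert-butyldimethylsilyl)oxy]-6-methylnona-6,8-dien-2-yn-4-ol, via alkenylalane 13 (not isolated)
Conditions: Me3Al (3.5 equiv), Cp2ZrCl2 (25 mol %), CH2Cl2, 0 °C to rt; then CH2=CHBr, ZnCl2 (20 mol %), Pd(PPh3)4 (5 mol %), THF, rt
Reagents that add atoms: trimethylaluminium, C[Al](C)C; vinyl bromide, C=CBr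
Why: Negishi zirconium-catalysed syn-methylalumination of the terminal alkyne (faster than the internal one), then palladium-catalysed coupling of the alkenylalane with retention, should give the E-trisubstituted C7=C8 and the diene terminus in one operation.

Step 12
Reactants: 14 dienynol
Product: 16 (2Z,4R,6E)-1-[(tert-butyldimethylsilyl)oxy]-2-iodo-6-methylnona-2,6,8-trien-4-ol, via cyclic alkenylalanate 15 (not isolated)
Conditions: NaAlH2(OCH2CH2OMe)2 (2.2 equiv), THF, 0 °C to rt; then I2, −78 °C
Reagents that add atoms: iodine, II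
Why: Hydroxyl-directed trans-hydroalumination of the propargylic alcohol delivers hydride to C11 and aluminium to C12 in a five-membered alanate, and iodination with retention places C10 cis to iodine (later cis to C13).

Step 13
Reactants: 16 iodo alcohol
Product: 17 (2Z,4R,6E)-1,4-bis[(tert-butyldimethylsilyl)oxy]-2-iodo-6-methylnona-2,6,8-triene (fragment B)
Conditions: TBSOTf, 2,6-lutidine, CH2Cl2, −78 °C
Reagents that add atoms: tert-butyldimethylsilyl triflate, CC(C)(C)[Si](C)(C)OS(=O)(=O)C(F)(F)F
Why: Silylation of the secondary allylic alcohol so that the alkenyl iodide can be lithiated.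

Step 14
Reactants: 17 fragment B; 8 fragment A
Product: 19 (1S,3R)-1-[(2Z,4R,6E)-1,4-bis(TBS-oxy)-6-methylnona-2,6,8-trien-2-yl]-3-[(2Z)-3-iodobut-2-en-1-yl]-2,2-dimethylcyclobutan-1-ol, via alkenyllithium 18 (not isolated)
Conditions: t-BuLi (2.1 equiv), Et2O, −78 °C; then 8, −78 °C; H2O
Reagents that add atoms: none
Why: Iodine–lithium exchange and 1,2-addition to the strained ketone are faster at −78 °C in ether than exchange with the second vinyl iodide or silyl migration; attack anti to the ring side chain should give mainly the drawn carbinol, and its C13 epimer converges in step 16.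

Step 15
Reactants: 19 open-chain cyclobutanol
Product: 21 (1R,10R,13S,3Z,7E,11Z)-10-(TBS-oxy)-12-[(TBS-oxy)methyl]-4,8,15,15-tetramethylbicyclo[11.1.1]pentadeca-3,7,11-trien-13-ol (overview numbering), via alkylborane 20 (not isolated)
Conditions: 9-BBN (2.5 equiv), THF, 0 °C to rt; then slow addition to Pd(dppf)Cl2 (10 mol %), AsPh3, Cs2CO3, DMF/THF/H2O, rt, 2 mM
Reagents that add atoms: none
Why: 9-BBN should hydroborate only the monosubstituted terminus of the 1,3-diene (boron on C5), and intramolecular B-alkyl Suzuki–Miyaura coupling with the (Z)-vinyl iodide under high dilution closes the 14-membered ring with retention of the Z geometry.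

Step 16
Reactants: 21 cyclobutanol-bridged 14-membered triene
Product: 23 (1R,10R,11R,3Z,7E)-10-(TBS-oxy)-12-[(TBS-oxy)methyl]-4,8,15,15-tetramethylbicyclo[9.3.1]pentadeca-3,7-dien-13-one (overview numbering, C12 epimers), via ring-opened radical 22 (not isolated)
Conditions: [Ir(dF(CF3)ppy)2(5,5'-d(CF3)bpy)]PF6 (2 mol %), 2,4,6-collidine (1 equiv), PhCF3 (5 mM), blue LEDs (450 nm), rt, degassed, no hydrogen-atom donor
Reagents that add atoms: none
Why: The excited trivalent iridium complex and collidine remove the O–H hydrogen by proton-coupled electron transfer, and the alkoxy radical at C13 opens the strained cyclobutane by β-scission of C13–C15 to the tertiary C15 radical 22, which faces a (Z)-enone C13(=O)–C12=C11 inside a 14-membered ring. C15 then adds across the ring to the β-carbon C11 (6-endo-trig), so the four-membered ring grows by C12 and C11 into the cyclohexanone while the 14-membered ring contracts to the 12-membered ring; the α-keto radical at C12 is reduced by the divalent iridium complex and the enolate is protonated by collidinium, which makes the process redox-neutral. The closest known reaction type is the photocatalytic ring expansion of 1-alkenylcycloalkanols to (n+2) cycloalkanones by alkoxy-radical β-scission and endo recombination with the unveiled enone. C11 is set by the olefin geometry in a chair-like transition state: with C2 pseudo-equatorial on the fixed C1, the (Z)-enone holds C10 cis to C13, a position that becomes axial, which gives the 1,11-trans bridge; C12 forms as a mixture that step 19 erases. The step needs cleavage of C13–C15 and not C13–C14, secured by the tertiary against the primary radical, and 6-endo and not 5-exo closure, secured by the carbonyl inside the tether, the stabilised α-keto radical and the substituent on C12. Without a hydrogen-atom donor the C15 radical should persist until it cyclises.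

Step 17
Reactants: 23 bicyclic dienone
Product: 24 (1R,3R,4S,7R,8R,10R,11R)-3,4:7,8-diepoxy-10-(TBS-oxy)-12-[(TBS-oxy)methyl]-4,8,15,15-tetramethylbicyclo[9.3.1]pentadecan-13-one (C12 epimers)
Conditions: D-fructose-derived Shi ketone (0.6 equiv), KHSO5 (Oxone), K2CO3, Bu4NHSO4, Na2B4O7 buffer, MeCN/CH2(OMe)2/H2O, 0 °C
Reagents that add atoms: potassium peroxymonosulfate, [K+].[O-]S(=O)(=O)OO
Why: Shi epoxidation, in which the chiral dioxirane should attack each trisubstituted alkene through the spiro transition state on the face that gives R at the CH carbon (C3 and C7), hence (3R,4S) from the Z and (7R,8R) from the E alkene, with the ketone and silyl ethers inert.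

Step 18
Reactants: 24 bis-epoxide
Product: 25 (1R,3R,4S,7R,8R,10R,11R)-3,4:7,8-diepoxy-10-hydroxy-12-(hydroxymethyl)-4,8,15,15-tetramethylbicyclo[9.3.1]pentadecan-13-one (C12 epimers)
Conditions: Bu4NF (4 equiv), AcOH (4 equiv), THF, 0 to 40 °C
Reagents that add atoms: none
Why: Acetic acid-buffered fluoride desilylation, chosen so that neither acid opens the 1,5-diepoxide nor free alkoxide triggers retro-aldol loss of C18.

Step 19
Reactants: 25 diol
Product: 27 (1R,3R,4S,7R,8R,10R,11S)-10-acetoxy-3,4:7,8-diepoxy-4,8,15,15-tetramethyl-12-methylidenebicyclo[9.3.1]pentadecan-13-one (CNP0339728.7), via diacetate 26 (not isolated)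
Conditions: Ac2O, Et3N, DMAP (cat.), CH2Cl2, 0 °C to rt; then DBU, rt
Reagents that add atoms: acetic anhydride, CC(=O)OC(C)=O
Why: Acetylation of both hydroxyls, then E1cB elimination of the primary β-acetoxy ketone (C12–H is α to C13=O), should unveil the exo-methylene enone and remove the C12 stereocentre, while the C10 acetate has no enolate in the β-position and stays.

**Compound list**

1 | (1R,5R)-(+)-α-pinene | CC1=CC[C@@H]2C[C@H]1C2(C)C | starting material
2 | 2-[(1S,3S)-3-acetyl-2,2-dimethylcyclobutyl]acetic acid | CC(=O)[C@H]1C[C@@H](CC(=O)O)C1(C)C | intermediate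
3 | 2-[(1S,3S)-3-acetoxy-2,2-dimethylcyclobutyl]acetic acid | CC(=O)O[C@H]1C[C@@H](CC(=O)O)C1(C)C | intermediate
4 | (1S,3R)-3-(2-hydroxyethyl)-2,2-dimethylcyclobutyl acetate | CC(=O)O[C@H]1C[C@@H](CCO)C1(C)C | intermediate
5 | (1S,3S)-2,2-dimethyl-3-(2-oxoethyl)cyclobutyl acetate | CC(=O)O[C@H]1C[C@@H](CC=O)C1(C)C | intermediate
6 | (1S,3R)-3-[(2Z)-3-iodobut-2-en-1-yl]-2,2-dimethylcyclobutyl acetate | CC(=O)O[C@H]1C[C@@H](C/C=C(/C)I)C1(C)C | intermediate
7 | (1S,3R)-3-[(2Z)-3-iodobut-2-en-1-yl]-2,2-dimethylcyclobutan-1-ol | O[C@H]1C[C@@H](C/C=C(/C)I)C1(C)C | intermediate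
8 | (3R)-3-[(2Z)-3-iodobut-2-en-1-yl]-2,2-dimethylcyclobutan-1-one (fragment A) | O=C1C[C@@H](C/C=C(/C)I)C1(C)C | intermediate
9 | but-2-yne-1,4-diol | OCC#CCO | starting material
10 | 4-[(tert-butyldimethylsilyl)oxy]but-2-yn-1-ol | OCC#CCO[Si](C)(C)C(C)(C)C | intermediate
11 | 4-[(tert-butyldimethylsilyl)oxy]but-2-ynal | O=CC#CCO[Si](C)(C)C(C)(C)C | intermediate
12 | (4R)-1-[(tert-butyldimethylsilyl)oxy]hepta-2,6-diyn-4-ol | C#CC[C@@H](O)C#CCO[Si](C)(C)C(C)(C)C | intermediate
13 | (E)-alkenyl(dimethyl)alane of 12, as its dimethylaluminium alkoxide (not isolated) | C[Al](C)/C=C(\C)C[C@@H](O[Al](C)C)C#CCO[Si](C)(C)C(C)(C)C | intermediate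
14 | (4R,6E)-1-[(tert-butyldimethylsilyl)oxy]-6-methylnona-6,8-dien-2-yn-4-ol | C=C/C=C(\C)C[C@@H](O)C#CCO[Si](C)(C)C(C)(C)C | intermediate
15 | sodium cyclic alkoxy(alkenyl)alanate of 14, aluminium on C12 (not isolated) | C=C/C=C(\C)C[C@H]1O[Al-](OCCOC)(OCCOC)C(CO[Si](C)(C)C(C)(C)C)=C1.[Na+] | intermediate
16 | (2Z,4R,6E)-1-[(tert-butyldimethylsilyl)oxy]-2-iodo-6-methylnona-2,6,8-trien-4-ol | C=C/C=C(\C)C[C@@H](O)/C=C(/CO[Si](C)(C)C(C)(C)C)I | intermediate
17 | (2Z,4R,6E)-1,4-bis[(tert-butyldimethylsilyl)oxy]-2-iodo-6-methylnona-2,6,8-triene (fragment B) | C=C/C=C(\C)C[C@@H](O[Si](C)(C)C(C)(C)C)/C=C(/CO[Si](C)(C)C(C)(C)C)I | intermediate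
18 | alkenyllithium from 17 (not isolated) | C=C/C=C(\C)C[C@@H](O[Si](C)(C)C(C)(C)C)/C=C(/CO[Si](C)(C)C(C)(C)C)[Li] | intermediate
19 | (1S,3R)-1-[(2Z,4R,6E)-1,4-bis(TBS-oxy)-6-methylnona-2,6,8-trien-2-yl]-3-[(2Z)-3-iodobut-2-en-1-yl]-2,2-dimethylcyclobutan-1-ol (major C13 epimer drawn) | C=C/C=C(\C)C[C@@H](O[Si](C)(C)C(C)(C)C)/C=C(/CO[Si](C)(C)C(C)(C)C)[C@]1(O)C[C@@H](C/C=C(/C)I)C1(C)C | intermediate
20 | B-alkyl-9-BBN from 19, boron on C5 (not isolated) | B1(CC/C=C(\C)C[C@@H](O[Si](C)(C)C(C)(C)C)/C=C(/CO[Si](C)(C)C(C)(C)C)[C@]2(O)C[C@@H](C/C=C(/C)I)C2(C)C)C2CCCC1CCC2 | intermediate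
21 | (1R,10R,13S,3Z,7E,11Z)-10-(TBS-oxy)-12-[(TBS-oxy)methyl]-4,8,15,15-tetramethylbicyclo[11.1.1]pentadeca-3,7,11-trien-13-ol (overview numbering; cyclobutane C13/C14/C1/C15) | O[C@]12C[C@@H](C/C=C(/C)CC/C=C(\C)C[C@@H](O[Si](C)(C)C(C)(C)C)/C=C1/CO[Si](C)(C)C(C)(C)C)C2(C)C | intermediate
22 | ring-opened 14-membered (3Z,7E,11Z)-trien-13-one with the tertiary radical at C15 on C1 (not isolated) | C[C](C)[C@@H]1C/C=C(/C)CC/C=C(\C)C[C@@H](O[Si](C)(C)C(C)(C)C)/C=C(/CO[Si](C)(C)C(C)(C)C)C(=O)C1 | intermediate
23 | (1R,10R,11R,3Z,7E)-10-(TBS-oxy)-12-[(TBS-oxy)methyl]-4,8,15,15-tetramethylbicyclo[9.3.1]pentadeca-3,7-dien-13-one (C12 epimers, centre removed in step 19) | CC(C)(C)[Si](C)(C)OCC1C(=O)C[C@H]2C/C=C(/C)CC/C=C(\C)C[C@@H](O[Si](C)(C)C(C)(C)C)[C@H]1C2(C)C | intermediate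
24 | (1R,3R,4S,7R,8R,10R,11R)-3,4:7,8-diepoxy-10-(TBS-oxy)-12-[(TBS-oxy)methyl]-4,8,15,15-tetramethylbicyclo[9.3.1]pentadecan-13-one (C12 epimers) | CC(C)(C)[Si](C)(C)OCC1C(=O)C[C@H]2C[C@H]3O[C@@]3(C)CC[C@H]3O[C@]3(C)C[C@@H](O[Si](C)(C)C(C)(C)C)[C@H]1C2(C)C | intermediate
25 | (1R,3R,4S,7R,8R,10R,11R)-3,4:7,8-diepoxy-10-hydroxy-12-(hydroxymethyl)-4,8,15,15-tetramethylbicyclo[9.3.1]pentadecan-13-one (C12 epimers) | OCC1C(=O)C[C@H]2C[C@H]3O[C@@]3(C)CC[C@H]3O[C@]3(C)C[C@@H](O)[C@H]1C2(C)C | intermediate
26 | 10-acetoxy-12-(acetoxymethyl) diacetate of 25 (not isolated) | CC(=O)OCC1C(=O)C[C@H]2C[C@H]3O[C@@]3(C)CC[C@H]3O[C@]3(C)C[C@@H](OC(C)=O)[C@H]1C2(C)C | intermediate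
27 | (1R,3R,4S,7R,8R,10R,11S)-10-acetoxy-3,4:7,8-diepoxy-4,8,15,15-tetramethyl-12-methylidenebicyclo[9.3.1]pentadecan-13-one (CNP0339728.7) | C=C1C(=O)C[C@H]2C[C@H]3O[C@@]3(C)CC[C@H]3O[C@]3(C)C[C@@H](OC(C)=O)[C@H]1C2(C)C | target

**Step count and risks**

Total step count: 19. Longest linear sequence: 13 steps (steps 1–7, then 14–19).

Steps most likely to fail:

Step 16. After β-scission the tertiary radical may take an allylic hydrogen across the 14-membered ring before it closes, or the ring conformation may force closure on the wrong enone face, which would lose the 1,11-trans relation. The fallback sets out from 19 and changes the order of ring formation. The open-chain cyclobutanol 19 is submitted to the same photocatalytic conditions, where an unconstrained chair-like 6-endo closure applies, and should give the cyclohexanone that carries the iodobutenyl chain on C1 and the dienyl chain on C11, F1. Hydroboration of its diene terminus with 9-BBN gives the alkylborane F2, and B-alkyl Suzuki–Miyaura macrocyclisation (Pd(dppf)Cl2, AsPh3, Cs2CO3, high dilution) closes the 12-membered ring directly. The route is rejoined at 23.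

Step 15. Oligomerisation may win over closure of a 14-membered ring that must span the trans-1,3 positions of the cyclobutane, and the free tertiary cyclobutanol may open by β-carbon elimination on palladium. The fallback sets out from 17 and 8 and makes the C4–C5 bond between the fragments first. Diene 17 is hydroborated (9-BBN) to the alkylborane F3, which is coupled with the unhindered vinyl iodide of ketone 8 (the flanked alkenyl iodide of F3 should react more slowly) to give the open-chain cyclobutanone alkenyl iodide F4. The 14-membered ring is then closed at C12–C13 by intramolecular Nozaki–Hiyama–Kishi addition of the alkenyl iodide to the strained ketone (CrCl2, NiCl2 cat., DMSO/THF, high dilution). The route is rejoined at 21.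

Step 17. Facial selectivity may be poor where the macrocycle shields the alkene face that the chiral dioxirane prefers, and the second alkene may convert incompletely. The fallback sets out from 23, postpones the oxidation and relies on substrate control. Buffered desilylation (Bu4NF, AcOH) gives the diene diol F5; acetylation to the diacetate F6 and DBU elimination give the dienyl enone acetate F7. Its two trisubstituted alkenes are then epoxidised from the ring periphery with dimethyldioxirane (acetone, −20 °C, neutral), which should leave the electron-poor exo-methylene alone. The route is rejoined at 27.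

**Further compounds**

F1 | step 16 | 2-[(TBS-oxy)methyl]cyclohexanone with the (2Z)-3-iodobut-2-enyl chain on C1 and the (1R,3E)-1-(TBS-oxy)-3-methylhexa-3,5-dienyl chain on C11 (C12 epimers) | CC(C)(C)[Si](C)(C)OCC1C(=O)C[C@@H](C/C=C(/C)I)C(C)(C)[C@@H]1[C@H](O[Si](C)(C)C(C)(C)C)C/C(C)=C/C=C
F2 | step 16 | B-alkyl-9-BBN from F1, boron on C5 | CC(C)(C)[Si](C)(C)OCC1C(=O)C[C@@H](C/C=C(/C)I)C(C)(C)[C@@H]1[C@H](O[Si](C)(C)C(C)(C)C)C/C(C)=C/CCB1C2CCCC1CCC2
F3 | step 15 | B-alkyl-9-BBN from 17, boron on C5 | C(C/C=C(\C)C[C@@H](O[Si](C)(C)C(C)(C)C)/C=C(/CO[Si](C)(C)C(C)(C)C)I)B1C2CCCC1CCC2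
F4 | step 15 | (3R)-2,2-dimethylcyclobutanone carrying the C2–C12 chain with the terminal (Z)-alkenyl iodide | O=C1C[C@@H](C/C=C(/C)CC/C=C(\C)C[C@@H](O[Si](C)(C)C(C)(C)C)/C=C(/CO[Si](C)(C)C(C)(C)C)I)C1(C)C
F5 | step 17 | (1R,10R,11R,3Z,7E)-10-hydroxy-12-(hydroxymethyl)-4,8,15,15-tetramethylbicyclo[9.3.1]pentadeca-3,7-dien-13-one (C12 epimers) | OCC1C(=O)C[C@H]2C/C=C(/C)CC/C=C(\C)C[C@@H](O)[C@H]1C2(C)C
F6 | step 17 | diacetate of F5 | CC(=O)OCC1C(=O)C[C@H]2C/C=C(/C)CC/C=C(\C)C[C@@H](OC(C)=O)[C@H]1C2(C)C
F7 | step 17 | (1R,10R,11S,3Z,7E)-10-acetoxy-4,8,15,15-tetramethyl-12-methylidenebicyclo[9.3.1]pentadeca-3,7-dien-13-one | C=C1C(=O)C[C@H]2C/C=C(/C)CC/C=C(\C)C[C@@H](OC(C)=O)[C@H]1C2(C)C
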